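Retrosynthetic overview
1. The target is a 14-membered cembranoid carbocycle (cembrane numbering used below: C1 carries the isopropyl group, C4 the ring methyl, C6 the OAc, C8 and C12 the CO2Me groups, C13 the OH). It is opened at C4–C5 to an acyclic seco-compound with an (E)-dienyl bromide at C4 and a primary alkyl bromide at C5, to be joined by a nickel-catalysed reductive cross-electrophile macrocyclisation.
2. Enabling feature: in the ring, C4–C5 links the methyl-bearing sp2 terminus (C4) of the C1=C2–C3=C4 diene to a stereochemically silent CH2 (C5) next to the oxygen-bearing C6. Both ends can therefore be carried as C–Br bonds through the assembly and joined without creating a stereocentre or an alkene geometry that is not already fixed.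
3. The seco-chain is assembled at C12–C13 by a catalytic asymmetric alkynylation (sets C13), followed by trans-hydrostannation and methoxycarbonylation (C11=C12 with its ester).
4. C5–C12 piece: (S)-glycidol (C6 stereocentre) → α-silyloxy aldehyde → Still–Gennari olefination (C7=C8). C13–C4 piece: copper-catalysed alkylboration of 3-methylbut-1-yne (C1=C2), then Suzuki–Miyaura coupling with (E)-2-bromo-1-iodopropene (C3=C4).
5. Ring formation: only the 14-membered carbocycle, in step 15; then OSiEt3 → OAc exchange at C6 and desilylation at C13.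

Key step: step 15

Assumption: (S,S)-ProPhenol is taken to direct the alkynyl group to the Si face of aldehyde 8 (giving the R carbinol); should the sense be the opposite, the (R,R)-ligand takes its place and nothing else changes.

Step 1
Reactants: 1 propyne
Product: 2 (E)-2-bromo-1-iodoprop-1-ene
Conditions: IBr, CH2Cl2, −78 °C
Reagents that add atoms: iodine monobromide, IBr
Why: Electrophilic anti addition of I–Br across the terminal alkyne (iodobromination) puts bromine on the internal carbon by Markovnikov opening of the iodonium ion and places I and Br trans, which fixes the (E) geometry needed later at C3=C4.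

Step 2
Reactants: 3 3-methylbut-1-yne; 4 tert-butyl(2-iodoethoxy)dimethylsilane
Product: 5 (E)-alkenyl pinacol boronate pinB–CH=C(iPr)–CH2CH2OTBS (boron cis to the CH2CH2OTBS arm)
Conditions: CuCl (10 mol%), Xantphos (11 mol%), B2pin2 (1.3 equiv), LiOt-Bu (1.5 equiv), DMF, rt
Reagents that add atoms: bis(pinacolato)diboron, CC1(C)OB(OC1(C)C)B1OC(C)(C)C(C)(C)O1
Why: Copper-catalysed alkylboration (carboboration) of a terminal alkyne: syn addition of Cu–Bpin with boron at the terminal carbon, then C-alkylation at copper by the primary iodide with retention, should give the trisubstituted alkene with Bpin cis to the new CH2CH2O arm (the future C1=C2).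

Step 3
Reactants: 5 (E)-alkenyl pinacol boronate; 2 (E)-2-bromo-1-iodoprop-1-ene
Product: 6 (3E,5E)-dienyl bromide TBS ether TBSO–CH2CH2–C(iPr)=CH–CH=C(CH3)Br
Conditions: Pd(PPh3)4 (5 mol%), K3PO4, THF/H2O, rt
Reagents that add atoms: none
Why: Suzuki–Miyaura coupling, stereoretentive at both alkenyl carbons; zerovalent palladium adds to the C–I bond of 2 far faster than to its C–Br bond, so the bromide survives as the later coupling handle at C4.

Step 4
Reactants: 6 dienyl bromide TBS ether
Product: 7 (3E,5E)-6-bromo-3-(propan-2-yl)hepta-3,5-dien-1-ol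
Conditions: HF·pyridine, pyridine, THF, 0 °C to rt
Reagents that add atoms: none
Why: Desilylation of a primary TBS ether by buffered HF, which leaves the alkenyl bromide and the diene untouched.

Step 5
Reactants: 7 dienyl bromide alcohol
Product: 8 (3E,5E)-6-bromo-3-(propan-2-yl)hepta-3,5-dienal
Conditions: Dess–Martin periodinane, pyridine, CH2Cl2, 0 °C; used at once
Reagents that add atoms: none
Why: Dess–Martin oxidation under buffered, non-basic conditions should give the β,γ-unsaturated aldehyde without moving the C1=C2 bond into conjugation.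

Step 6
Reactants: 9 (S)-glycidol
Product: 10 (2S)-3-bromopropane-1,2-diol
Conditions: LiBr, AcOH, THF, 0 °C to rt
Reagents that add atoms: lithium bromide, [Li+].[Br-]
Why: Regioselective SN2 opening of the epoxide at its unsubstituted carbon by bromide under buffered acid (halohydrin formation) leaves the stereocentre (future C6) untouched.

Step 7
Reactants: 10 (2S)-3-bromopropane-1,2-diol
Product: 11 (2S)-3-bromo-1,2-bis[(triethylsilyl)oxy]propane
Conditions: Et3SiCl, imidazole, DMF, 0 °C to rt
Reagents that add atoms: chlorotriethylsilane, CC[Si](CC)(CC)Cl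
Why: Standard silylation of both hydroxyl groups (silyl ether formation).

Step 8
Reactants: 11 bis(triethylsilyl) ether
Product: 12 (2S)-3-bromo-2-[(triethylsilyl)oxy]propanal
Conditions: (COCl)2, DMSO, CH2Cl2, −78 to −30 °C; then Et3N, −78 °C
Reagents that add atoms: none
Why: Swern oxidation: the primary triethylsilyl ether is cleaved and oxidised in one operation while the secondary one is inert, and the base acts only at low temperature, so the α-silyloxy aldehyde should form without epimerisation or loss of HBr.

Step 9
Reactants: 13 methyl bis(2,2,2-trifluoroethyl)phosphonoacetate; 14 4-bromobut-1-yne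
Product: 15 methyl 2-[bis(2,2,2-trifluoroethoxy)phosphoryl]hex-5-ynoate (racemic)
Conditions: NaH, DMF, 0 °C; then 14, 0 to 40 °C
Reagents that add atoms: none
Why: C-Alkylation (SN2) of the sodium phosphonoacetate by the primary bromide puts the future C9–C12 chain on the olefination reagent.

Step 10
Reactants: 15 alkylated phosphonate; 12 (2S)-3-bromo-2-[(triethylsilyl)oxy]propanal
Product: 16 methyl (2Z,4S)-5-bromo-2-(but-3-yn-1-yl)-4-[(triethylsilyl)oxy]pent-2-enoate
Conditions: KN(SiMe3)2, 18-crown-6, THF, −78 °C; then 12, −78 °C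
Reagents that add atoms: none
Why: Still–Gennari olefination: the electron-poor bis(trifluoroethyl) phosphonate eliminates kinetically to the (Z)-trisubstituted enoate (ester cis to C6), and the low temperature keeps the α-stereocentre of 12 intact.

Step 11
Reactants: 16 (Z)-enoate alkyne; 8 dienyl bromide aldehyde
Product: 18 propargylic alcohol (R at the new carbinol carbon C13), via methylzinc acetylide 17 (not isolated)
Conditions: 16 (2 equiv), Me2Zn (3 equiv), (S,S)-ProPhenol (20 mol%), Ph3P=O (40 mol%), toluene, 0 °C; then 8, 4 °C; H2O work-up; excess 16 recovered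
Reagents that add atoms: none
Why: Zinc–ProPhenol-catalysed asymmetric alkynylation of an aldehyde: the dinuclear zinc complex binds aldehyde and zinc acetylide and transfers the alkynyl group to one carbonyl face (the Si face is needed), which sets the new carbinol centre (R, the future C13) under catalyst control.

Step 12
Reactants: 18 propargylic alcohol
Product: 19 (Z)-alkenylstannane (Bu3Sn on C12, H on C11, C10 chain cis to tin)
Conditions: Bu3SnH (1.1 equiv, slow addition), [Cp*RuCl]4 (2.5 mol%), CH2Cl2, rt
Reagents that add atoms: tributyltin hydride, CCCC[SnH](CCCC)CCCC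
Why: Hydroxyl-directed ruthenium-catalysed trans-hydrostannation of a propargylic alcohol: tin goes to the alkyne carbon next to the carbinol and hydrogen adds anti, giving the (Z)-alkenylstannane with the C10 chain cis to tin.

Step 13
Reactants: 19 (Z)-alkenylstannane
Product: 20 hydroxy diester (CO2Me on C12, cis to the C10 chain)
Conditions: Pd(OAc)2 (10 mol%), Ph3As (20 mol%), 1,4-benzoquinone (1.5 equiv), CO (1 atm), MeOH, rt
Reagents that add atoms: carbon monoxide, [C-]#[O+]; methanol, CO
Why: Hydroxyl-assisted oxidative methoxycarbonylation of the alkenylstannane (tin-to-palladium transmetalation, CO insertion, methanolysis) replaces tin by CO2Me with retention and gives the Morita–Baylis–Hillman-type ester; benzoquinone holds the catalyst as divalent palladium, which does not add to the dienyl bromide.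

Step 14
Reactants: 20 hydroxy diester
Product: 21 seco-compound with C13–OTBS and C6–OSiEt3 (alkyl bromide at C5, dienyl bromide at C4)
Conditions: TBSOTf, 2,6-lutidine, CH2Cl2, −78 °C
Reagents that add atoms: tert-butyldimethylsilyl trifluoromethanesulfonate, CC(C)(C)[Si](C)(C)OS(=O)(=O)C(F)(F)F
Why: Silyl ether formation with the reactive silyl triflate protects the hindered allylic alcohol so that the later acetyl transfer can only reach C6.

Step 15
Reactants: 21 seco-dibromide
Product: 22 14-membered macrocycle with C6–OSiEt3 and C13–OTBS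
Conditions: NiBr2(dme) (20 mol%), 4,4′-di-tert-butyl-2,2′-bipyridine (25 mol%), Mn powder (3 equiv), DMPU/THF, 40 °C; 21 added by syringe pump (final 2 mM)
Reagents that add atoms: none
Why: Proposed new method: zerovalent nickel (formed from NiBr2(dme) by Mn) should add to the C4–Br bond of the dienyl bromide with retention, a monovalent nickel species should abstract bromine from the primary C5–Br bond, and capture of the C5 radical by the alkenylnickel centre of the same molecule followed by reductive elimination from trivalent nickel forms C4–C5. The closest known reaction is the intermolecular nickel-catalysed reductive cross-electrophile coupling of alkenyl bromides with primary alkyl bromides, which is stereoretentive and tolerates esters and silyl ethers; new here is its use to close a macrocycle. The 14-membered carbocycle closes end to end at the metal (radical capture gives a 15-membered nickelacycle that contracts by reductive elimination), so no exo/endo question arises. No stereocentre is formed: the (3E) geometry is carried over from the (E)-alkenyl bromide, and C6, next to the radical carbon, is not involved. The step needs cross- over homo-coupling and ring closure over oligomerisation or hydrodebromination; the first is secured because the sp2 and sp3 C–Br bonds are activated by different elementary steps, the second by slow addition at high dilution and by the two (Z)-enoates and the diene, which limit the conformational freedom of the chain. C6 carries a silyl ether and not the acetate at this stage, so the C5 radical cannot undergo a 1,2-acyloxy shift and zerovalent nickel finds no allylic ester to ionise.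

Step 16
Reactants: 22 bis-silyl macrocycle
Product: 23 macrocycle with C6–OAc and C13–OTBS
Conditions: Ac2O (3 equiv), Bi(OTf)3 (2 mol%), CH2Cl2, −20 to 0 °C
Reagents that add atoms: acetic anhydride, CC(=O)OC(C)=O
Why: Lewis-acid-catalysed acetylative cleavage of a silyl ether (direct silyl ether to acetate exchange): the activated anhydride acylates the ether oxygen and Et3SiOAc leaves, so the C6–O bond and configuration are kept and no free C6 hydroxyl appears that could lactonise onto the cis ester, while the bulkier TBS ether should react much more slowly.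

Step 17
Reactants: 23 C13–OTBS acetate
Product: 24 CNP0189703.2 (target)
Conditions: HF·pyridine, pyridine, THF, 0 °C to rt
Reagents that add atoms: none
Why: Fluoride-mediated desilylation of the remaining secondary TBS ether under buffered conditions that spare the acetate, both methyl esters and the diene.

Compound list
1 | propyne | CC#C | starting material
2 | (1E)-2-bromo-1-iodoprop-1-ene | C/C(Br)=C\I | intermediate
3 | 3-methylbut-1-yne | CC(C)C#C | starting material
4 | tert-butyl(2-iodoethoxy)dimethylsilane | CC(C)(C)[Si](C)(C)OCCI | starting material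
5 | 2-[(1E)-4-{[tert-butyl(dimethyl)silyl]oxy}-2-(propan-2-yl)but-1-en-1-yl]-4,4,5,5-tetramethyl-1,3,2-dioxaborolane | CC(C)/C(CCO[Si](C)(C)C(C)(C)C)=C/B1OC(C)(C)C(C)(C)O1 | intermediate
6 | tert-butyl{[(3E,5E)-6-bromo-3-(propan-2-yl)hepta-3,5-dien-1-yl]oxy}dimethylsilane | CC(C)/C(CCO[Si](C)(C)C(C)(C)C)=C/C=C(\C)Br | intermediate
7 | (3E,5E)-6-bromo-3-(propan-2-yl)hepta-3,5-dien-1-ol | CC(C)/C(CCO)=C/C=C(\C)Br | intermediate
8 | (3E,5E)-6-bromo-3-(propan-2-yl)hepta-3,5-dienal | CC(C)/C(CC=O)=C/C=C(\C)Br | intermediate
9 | (2S)-oxiran-2-ylmethanol ((S)-glycidol) | OC[C@H]1CO1 | starting material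
10 | (2S)-3-bromopropane-1,2-diol | OC[C@H](O)CBr | intermediate
11 | (2S)-3-bromo-1,2-bis[(triethylsilyl)oxy]propane | CC[Si](CC)(CC)OC[C@H](O[Si](CC)(CC)CC)CBr | intermediate
12 | (2S)-3-bromo-2-[(triethylsilyl)oxy]propanal | O=C[C@H](O[Si](CC)(CC)CC)CBr | intermediate
13 | methyl 2-[bis(2,2,2-trifluoroethoxy)phosphoryl]acetate | COC(=O)CP(=O)(OCC(F)(F)F)OCC(F)(F)F | starting material
14 | 4-bromobut-1-yne | C#CCCBr | starting material
15 | methyl 2-[bis(2,2,2-trifluoroethoxy)phosphoryl]hex-5-ynoate (racemic at C2) | COC(=O)C(CCC#C)P(=O)(OCC(F)(F)F)OCC(F)(F)F | intermediate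
16 | methyl (2Z,4S)-5-bromo-2-(but-3-yn-1-yl)-4-[(triethylsilyl)oxy]pent-2-enoate | COC(=O)/C(CCC#C)=C\[C@H](O[Si](CC)(CC)CC)CBr | intermediate
17 | methyl{(5Z,7S)-8-bromo-5-(methoxycarbonyl)-7-[(triethylsilyl)oxy]oct-5-en-1-yn-1-yl}zinc (methylzinc acetylide of 16) | C[Zn]C#CCC/C(C(=O)OC)=C/[C@H](O[Si](CC)(CC)CC)CBr | intermediate
18 | methyl (2Z,4S)-5-bromo-2-[(5R,7E,9E)-10-bromo-5-hydroxy-7-(propan-2-yl)undeca-7,9-dien-3-yn-1-yl]-4-[(triethylsilyl)oxy]pent-2-enoate | COC(=O)/C(CCC#C[C@H](O)C/C(C(C)C)=C\C=C(/C)Br)=C\[C@H](O[Si](CC)(CC)CC)CBr | intermediate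
19 | methyl (2Z,4S)-5-bromo-2-[(3Z,5R,7E,9E)-10-bromo-5-hydroxy-7-(propan-2-yl)-4-(tributylstannyl)undeca-3,7,9-trien-1-yl]-4-[(triethylsilyl)oxy]pent-2-enoate | COC(=O)/C(CC/C=C(\[Sn](CCCC)(CCCC)CCCC)[C@H](O)C/C(C(C)C)=C\C=C(/C)Br)=C\[C@H](O[Si](CC)(CC)CC)CBr | intermediate
20 | methyl (2Z,4S)-5-bromo-2-[(3Z,5R,7E,9E)-10-bromo-5-hydroxy-4-(methoxycarbonyl)-7-(propan-2-yl)undeca-3,7,9-trien-1-yl]-4-[(triethylsilyl)oxy]pent-2-enoate | COC(=O)/C(CC/C=C(\C(=O)OC)[C@H](O)C/C(C(C)C)=C\C=C(/C)Br)=C\[C@H](O[Si](CC)(CC)CC)CBr | intermediate
21 | methyl (2Z,4S)-5-bromo-2-[(3Z,5R,7E,9E)-10-bromo-5-{[tert-butyl(dimethyl)silyl]oxy}-4-(methoxycarbonyl)-7-(propan-2-yl)undeca-3,7,9-trien-1-yl]-4-[(triethylsilyl)oxy]pent-2-enoate | COC(=O)/C(CC/C=C(\C(=O)OC)[C@H](O[Si](C)(C)C(C)(C)C)C/C(C(C)C)=C\C=C(/C)Br)=C\[C@H](O[Si](CC)(CC)CC)CBr | intermediate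
22 | dimethyl (1Z,5Z,7R,9E,11E,14R)-14-{[tert-butyl(dimethyl)silyl]oxy}-9-methyl-12-(propan-2-yl)-7-[(triethylsilyl)oxy]cyclotetradeca-1,5,9,11-tetraene-1,5-dicarboxylate | COC(=O)/C1=C\[C@H](O[Si](CC)(CC)CC)C/C(C)=C/C=C(/C(C)C)C[C@@H](O[Si](C)(C)C(C)(C)C)/C(C(=O)OC)=C/CC1 | intermediate
23 | dimethyl (1Z,5Z,7R,9E,11E,14R)-7-(acetyloxy)-14-{[tert-butyl(dimethyl)silyl]oxy}-9-methyl-12-(propan-2-yl)cyclotetradeca-1,5,9,11-tetraene-1,5-dicarboxylate | COC(=O)/C1=C\[C@H](OC(C)=O)C/C(C)=C/C=C(/C(C)C)C[C@@H](O[Si](C)(C)C(C)(C)C)/C(C(=O)OC)=C/CC1 | intermediate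
24 | dimethyl (1Z,5Z,7R,9E,11E,14R)-7-(acetyloxy)-14-hydroxy-9-methyl-12-(propan-2-yl)cyclotetradeca-1,5,9,11-tetraene-1,5-dicarboxylate (CNP0189703.2; cembrane numbering 6R,13R) | COC(=O)/C1=C\[C@H](OC(C)=O)C/C(C)=C/C=C(/C(C)C)C[C@@H](O)/C(C(=O)OC)=C/CC1 | target

Total step count: 17.
Longest linear sequence: 11 steps (steps 6, 7, 8, 10 and 11–17; the branch through steps 2–5 and 11–17 is equally long).

Steps most likely to fail

Step 15 (proposed new method). Intermolecular coupling to oligomers and hydrodebromination at C5 or C4 may outrun ring closure, and an alkylnickel intermediate may lose the β-silyloxy group. The fallback sets out from 21 and separates the two events along a two-electron path with no free C5 radical. Copper-catalysed borylation of the primary C–Br bond (B2pin2, CuI, PPh3, LiOMe, DMF, rt; alkenyl bromides are inert under these conditions) should give the primary alkyl pinacol boronate F1. A B-alkyl Suzuki–Miyaura macrocyclisation of the boronate with its own dienyl bromide (Pd(OAc)2, SPhos, K3PO4, THF/H2O, 60 °C, high dilution) then closes the same C4–C5 bond and comes back to the route at 22.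

Step 11. The unbranched, enolisable β,γ-unsaturated aldehyde may give poor facial selectivity through an unselective background addition, and the C1=C2 bond may drift into conjugation. The fallback sets out from 16 and 8. Ligand-free addition of the zinc acetylide 17 (Me2Zn, toluene, 0 °C) gives 18 mixed with its carbinol epimer F2. Dess–Martin oxidation of the mixture (pyridine-buffered, 0 °C) gives the single ynone F3. Noyori asymmetric transfer hydrogenation of the ynone (RuCl[(R,R)-TsDPEN](p-cymene), or its antipode as the facial sense requires, HCO2H/Et3N, rt) sets the carbinol under catalyst control and comes back to the route at 18.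

Step 13. Transient zerovalent palladium may insert into the dienyl C–Br bond before benzoquinone reoxidises it (carbonylation or homocoupling at C4), and protodestannation may compete. The fallback sets out from 19. Iododestannation (I2, CH2Cl2, −78 to 0 °C) should give, with retention, the (Z)-alkenyl iodide F4. Carbonylation of the iodide under zerovalent palladium (PdCl2(PPh3)2, CO (1 atm), MeOH, Et3N, rt), where the C–I bond reacts far faster than the hindered dienyl C–Br bond, comes back to the route at 20.

Further compounds
F1 | step 15 | methyl (2Z,4R)-2-[(3Z,5R,7E,9E)-10-bromo-5-{[tert-butyl(dimethyl)silyl]oxy}-4-(methoxycarbonyl)-7-(propan-2-yl)undeca-3,7,9-trien-1-yl]-5-(4,4,5,5-tetramethyl-1,3,2-dioxaborolan-2-yl)-4-[(triethylsilyl)oxy]pent-2-enoate | COC(=O)/C(CC/C=C(\C(=O)OC)[C@H](O[Si](C)(C)C(C)(C)C)C/C(C(C)C)=C\C=C(/C)Br)=C\[C@H](O[Si](CC)(CC)CC)CB1OC(C)(C)C(C)(C)O1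
F2 | step 11 | methyl (2Z,4S)-5-bromo-2-[(5S,7E,9E)-10-bromo-5-hydroxy-7-(propan-2-yl)undeca-7,9-dien-3-yn-1-yl]-4-[(triethylsilyl)oxy]pent-2-enoate | COC(=O)/C(CCC#C[C@@H](O)C/C(C(C)C)=C\C=C(/C)Br)=C\[C@H](O[Si](CC)(CC)CC)CBr
F3 | step 11 | methyl (2Z,4S)-5-bromo-2-[(7E,9E)-10-bromo-5-oxo-7-(propan-2-yl)undeca-7,9-dien-3-yn-1-yl]-4-[(triethylsilyl)oxy]pent-2-enoate | COC(=O)/C(CCC#CC(=O)C/C(C(C)C)=C\C=C(/C)Br)=C\[C@H](O[Si](CC)(CC)CC)CBr
F4 | step 13 | methyl (2Z,4S)-5-bromo-2-[(3Z,5R,7E,9E)-10-bromo-5-hydroxy-4-iodo-7-(propan-2-yl)undeca-3,7,9-trien-1-yl]-4-[(triethylsilyl)oxy]pent-2-enoate | COC(=O)/C(CC/C=C(\I)[C@H](O)C/C(C(C)C)=C\C=C(/C)Br)=C\[C@H](O[Si](CC)(CC)CC)CBr
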